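**Retrosynthetic overview**

1. Target 13 comes from the doubly protected benzofuranone 11 by desilylation at O6 and, as the very last operation, ammonolysis of the ketal benzoate at C2.
2. 11 comes from open-chain aldehyde 10 by palladium-catalysed acylation of the aryl bromide with the formyl group. This makes the C3a–C3 bond and closes the furanone ring (ring B, O1–C2–C3–C3a–C7a); benzene ring A is present from the start, so ring B is the only ring formed.
3. The strategy rests on C2 of ring B: a fully substituted mixed ketal carbon (bonded to O1, the hemiketal oxygen, carbonyl C3 and farnesyl C1') that carries no hydrogen. An aldehyde holding this carbon cannot enolise, so its configuration passes unchanged into the ring.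
4. 10 comes from racemic α-aryloxy aldehyde 9 by amine-catalysed enantioselective α-benzoyloxylation, which sets C2.
5. 9 comes from 4-bromoresorcinol (1), ethyl bromoacetate (3) and (2E,6E)-farnesyl bromide (5) by monosilylation, O-alkylation, enolate farnesylation and half-reduction.

Key step: step 6

Assumption: the free C2 hemiketal of 13 can in principle open to the 1-(2,4-dihydroxyphenyl)-1,2-dione and reclose on either face; it is taken to hold its configuration at or below 0 °C near neutral pH, which is why it is unmasked only in the last step.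

**Step 1**
Reactants: 1 4-bromoresorcinol
Product: 2 2-bromo-5-(triisopropylsilyloxy)phenol
Conditions: i-Pr3SiCl (1.0 equiv), imidazole, DMF, −20 → 0 °C
Reagents that add atoms: triisopropylsilyl chloride, CC(C)[Si](Cl)(C(C)C)C(C)C
Why: Imidazole-promoted phenol silylation with a bulky chlorosilane should occur at the unhindered hydroxyl para to bromine rather than at the hydroxyl flanked by bromine, and any regioisomer or bis-ether is removed by chromatography.

**Step 2**
Reactants: 2 2-bromo-5-(triisopropylsilyloxy)phenol; 3 ethyl bromoacetate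
Product: 4 ethyl 2-[2-bromo-5-(triisopropylsilyloxy)phenoxy]acetate
Conditions: K2CO3, acetone, 50 °C
Reagents that add atoms: none
Why: Williamson ether synthesis of the remaining phenol with a primary α-bromo ester under carbonate, conditions the aryl triisopropylsilyl ether tolerates.

**Step 3**
Reactants: 4 ethyl 2-[2-bromo-5-(triisopropylsilyloxy)phenoxy]acetate; 5 (2E,6E)-farnesyl bromide
Product: 7 ethyl (4E,8E)-2-[2-bromo-5-(triisopropylsilyloxy)phenoxy]-5,9,13-trimethyltetradeca-4,8,12-trienoate (racemic), via lithium ester enolate 6 (not isolated)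
Conditions: LiN(i-Pr)2 (commercial solution, 1.05 equiv), THF, −78 °C (ester added to the base); then 5, DMPU, −78 → −30 °C
Reagents that add atoms: none
Why: SN2 alkylation of an ester lithium enolate with a primary allylic bromide leaves the E alkenes untouched, and the new centre may be racemic because it is made planar again in step 5.

**Step 4**
Reactants: 7 ethyl (4E,8E)-2-[2-bromo-5-(triisopropylsilyloxy)phenoxy]-5,9,13-trimethyltetradeca-4,8,12-trienoate
Product: 9 (4E,8E)-2-[2-bromo-5-(triisopropylsilyloxy)phenoxy]-5,9,13-trimethyltetradeca-4,8,12-trienal (racemic), via aluminium hemiacetal 8 (not isolated)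
Conditions: i-Bu2AlH (1.1 equiv), CH2Cl2, −78 °C; MeOH, then aq. KNaC4H4O6
Reagents that add atoms: none
Why: Partial reduction of an α-aryloxy ester with i-Bu2AlH at −78 °C stops at the chelated aluminium hemiacetal, which releases the aldehyde only on work-up, while the aryl bromide, silyl ether and alkenes are inert.

**Step 5**
Reactants: 9 (4E,8E)-2-[2-bromo-5-(triisopropylsilyloxy)phenoxy]-5,9,13-trimethyltetradeca-4,8,12-trienal
Product: 10 (2S,4E,8E)-2-(benzoyloxy)-2-[2-bromo-5-(triisopropylsilyloxy)phenoxy]-5,9,13-trimethyltetradeca-4,8,12-trienal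
Conditions: (PhCO2)2 (1.2 equiv), 9-amino-9-deoxy-epi-quinine (20 mol %), Cl3CCO2H (20 mol %), 2,6-di-tert-butyl-4-methylphenol (10 mol %), THF, rt
Reagents that add atoms: dibenzoyl peroxide, O=C(OOC(=O)c1ccccc1)c1ccccc1
Why: Proposed new method: the primary amine condenses with 9 to an iminium ion that tautomerises to an enamine whose nucleophilic carbon carries the aryloxy and farnesylmethyl groups (the racemic centre of 9 is erased here, so both enantiomers converge), this carbon attacks the O–O bond of the peroxide, which is held by the protonated quinuclidine, from one face, and hydrolysis of the α-benzoyloxy iminium ion releases 10; the closest known reaction type is the cinchona primary amine catalysed enantioselective α-benzoyloxylation of α-branched (α-aryl α-alkyl) aldehydes with benzoyl peroxide, which has not been shown with an α-aryloxy substituent; the C2 stereocenter is set by catalyst control, the (S) sense with the quinine-derived amine being a working assignment that must be proven (the quinidine-derived pseudo-enantiomer would give the mirror image), and 10, having no α-hydrogen, cannot racemise by enolisation.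

**Step 6**
Reactants: 10 (2S,4E,8E)-2-(benzoyloxy)-2-[2-bromo-5-(triisopropylsilyloxy)phenoxy]-5,9,13-trimethyltetradeca-4,8,12-trienal
Product: 11 (2S)-2-(benzoyloxy)-2-[(2E,6E)-3,7,11-trimethyldodeca-2,6,10-trien-1-yl]-6-(triisopropylsilyloxy)benzofuran-3(2H)-one
Conditions: Pd2(dba)3 (5 mol %), rac-BINAP (12 mol %), Cs2CO3 (1.5 equiv, dried), 1,4-dioxane, 100 °C
Reagents that add atoms: none
Why: Zerovalent palladium inserts into the C–Br bond of 10; the arylpalladium bromide then either adds across the neighbouring formyl C=O, the palladium alkoxide losing β-hydride, or activates the formyl C–H to an aryl acyl palladacycle that reductively eliminates, and Cs2CO3 takes up the HBr in both cases. The closest known reaction type is the palladium-catalysed intramolecular acylation of aryl bromides with tethered aldehydes, which is established for aldehydes with a quaternary α-carbon. Ring B (O1–C2–C3–C3a–C7a) closes by C3a–C3 bond formation, a 5-exo-trig addition in the carbopalladation picture. No stereocenter is formed and no bond to C2 is touched; as C2 bears no hydrogen, the aldehyde can neither enolise nor undergo α-arylation, so the configuration from step 5 is carried over. The step needs chemoselectivity for acylation over Heck insertion into the C4=C5 alkene, decarbonylation and attack on the benzoate; this is expected from the proximity of the formyl group (five-membered closure against six-membered closure onto a trisubstituted alkene), from the chelating bisphosphine that leaves little room for alkene coordination, and from dry, weakly nucleophilic carbonate.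

**Step 7**
Reactants: 11 (2S)-2-(benzoyloxy)-2-[(2E,6E)-3,7,11-trimethyldodeca-2,6,10-trien-1-yl]-6-(triisopropylsilyloxy)benzofuran-3(2H)-one
Product: 12 (2S)-2-(benzoyloxy)-6-hydroxy-2-[(2E,6E)-3,7,11-trimethyldodeca-2,6,10-trien-1-yl]benzofuran-3(2H)-one
Conditions: HF·pyridine, pyridine, THF, 0 °C → rt
Reagents that add atoms: none
Why: Fluoride-mediated cleavage of the aryl silyl ether in a pyridine-buffered medium leaves the ketal benzoate and the alkenes alone, and C2 stays locked as its benzoate.

**Step 8**
Reactants: 12 (2S)-2-(benzoyloxy)-6-hydroxy-2-[(2E,6E)-3,7,11-trimethyldodeca-2,6,10-trien-1-yl]benzofuran-3(2H)-one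
Product: 13 (2R)-2,6-dihydroxy-2-[(2E,6E)-3,7,11-trimethyldodeca-2,6,10-trien-1-yl]benzofuran-3(2H)-one
Conditions: NH3 (0.4 M in THF, excess), 0 °C; cold pH 7 phosphate buffer
Reagents that add atoms: none
Why: Ammonolysis of an activated, anomeric-type ester (its leaving group is a hemiketal oxygen next to a ketone) cleaves the acyl–oxygen bond only, so the C2–O bond and the configuration are retained; the descriptor changes from S to R solely because OH ranks below O1.

**Compound list**

1 | 4-bromoresorcinol | Oc1ccc(Br)c(O)c1 | starting material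
2 | 2-bromo-5-(triisopropylsilyloxy)phenol | Oc1cc(O[Si](C(C)C)(C(C)C)C(C)C)ccc1Br | intermediate
3 | ethyl bromoacetate | CCOC(=O)CBr | starting material
4 | ethyl 2-[2-bromo-5-(triisopropylsilyloxy)phenoxy]acetate | CCOC(=O)COc1cc(O[Si](C(C)C)(C(C)C)C(C)C)ccc1Br | intermediate
5 | (2E,6E)-farnesyl bromide | CC(C)=CCC/C(C)=C/CC/C(C)=C/CBr | starting material
6 | lithium enolate of 4 (not isolated) | [Li+].CCOC([O-])=COc1cc(O[Si](C(C)C)(C(C)C)C(C)C)ccc1Br | intermediate
7 | ethyl (4E,8E)-2-[2-bromo-5-(triisopropylsilyloxy)phenoxy]-5,9,13-trimethyltetradeca-4,8,12-trienoate, racemic | CC(C)=CCC/C(C)=C/CC/C(C)=C/CC(Oc1cc(O[Si](C(C)C)(C(C)C)C(C)C)ccc1Br)C(=O)OCC | intermediate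
8 | diisobutylaluminium hemiacetal of 7 (not isolated) | CC(C)=CCC/C(C)=C/CC/C(C)=C/CC(Oc1cc(O[Si](C(C)C)(C(C)C)C(C)C)ccc1Br)C(OCC)O[Al](CC(C)C)CC(C)C | intermediate
9 | (4E,8E)-2-[2-bromo-5-(triisopropylsilyloxy)phenoxy]-5,9,13-trimethyltetradeca-4,8,12-trienal, racemic | CC(C)=CCC/C(C)=C/CC/C(C)=C/CC(Oc1cc(O[Si](C(C)C)(C(C)C)C(C)C)ccc1Br)C=O | intermediate
10 | (2S,4E,8E)-2-(benzoyloxy)-2-[2-bromo-5-(triisopropylsilyloxy)phenoxy]-5,9,13-trimethyltetradeca-4,8,12-trienal | CC(C)=CCC/C(C)=C/CC/C(C)=C/C[C@@](OC(=O)c1ccccc1)(Oc1cc(O[Si](C(C)C)(C(C)C)C(C)C)ccc1Br)C=O | intermediate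
11 | (2S)-2-(benzoyloxy)-2-[(2E,6E)-3,7,11-trimethyldodeca-2,6,10-trien-1-yl]-6-(triisopropylsilyloxy)benzofuran-3(2H)-one | CC(C)=CCC/C(C)=C/CC/C(C)=C/C[C@@]1(OC(=O)c3ccccc3)Oc2cc(O[Si](C(C)C)(C(C)C)C(C)C)ccc2C1=O | intermediate
12 | (2S)-2-(benzoyloxy)-6-hydroxy-2-[(2E,6E)-3,7,11-trimethyldodeca-2,6,10-trien-1-yl]benzofuran-3(2H)-one | CC(C)=CCC/C(C)=C/CC/C(C)=C/C[C@@]1(OC(=O)c3ccccc3)Oc2cc(O)ccc2C1=O | intermediate
13 | (2R)-2,6-dihydroxy-2-[(2E,6E)-3,7,11-trimethyldodeca-2,6,10-trien-1-yl]benzofuran-3(2H)-one | CC(C)=CCC/C(C)=C/CC/C(C)=C/C[C@@]1(O)Oc2cc(O)ccc2C1=O | target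

**Step count**

Total steps: 8. Longest linear sequence: 8 steps (from 1).

**Steps most likely to fail**

1. Step 5 (proposed new method). The enamine may form slowly at the fully substituted carbon, its geometry (aryloxy against alkyl) may be poorly defined so that facial discrimination is low, and the amine catalyst may be consumed by acylation or oxidation. The fallback sets out from 9 and gives up asymmetric catalysis for resolution. Aldehyde 9 is treated with N-methyl-O-benzoylhydroxylamine hydrochloride (DMSO, rt); condensation to an N-benzoyloxy enamine, [3,3]-sigmatropic shift and hydrolysis, a known α-oxybenzoylation of α-branched aldehydes, should give the racemic 2-(benzoyloxy) aldehyde F1. Preparative chromatography on a polysaccharide carbamate chiral stationary phase then separates F1 into 10 and the (2R)-enantiomer F2, which is discarded. The fallback comes back to the route at 10.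

2. Step 6 (key step). The arylpalladium intermediate may insert into the C4=C5 alkene (Heck pathway, six-membered closure), lose CO after acyl formation, or be reduced to the debrominated arene. The fallback sets out from 10 and closes the same C3a–C3 bond at the alcohol oxidation level without palladium. Nickel-catalysed reductive 1,2-arylation of the formyl group (NiBr2(MeOCH2CH2OMe), 2,6-bis(pyrazol-1-yl)pyridine, Zn, Et3SiCl, N,N-dimethylacetamide, rt) should give the (2S)-2-(benzoyloxy)-3-(triethylsilyloxy)-6-(triisopropylsilyloxy)-2-farnesyl-2,3-dihydrobenzofuran F3 as a mixture of C3 epimers; trapping as the silyl ether keeps a free alkoxide from taking over the neighbouring benzoyl group. Selective removal of the alkyl triethylsilyl ether (pyridinium p-toluenesulfonate, MeOH, 0 °C; the aryl triisopropylsilyl ether stays) gives the 3-hydroxy compound F4. Dess–Martin oxidation (NaHCO3, CH2Cl2) removes the C3 stereocenter and comes back to the route at 11.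

3. Step 8. The hemiketal oxygen set free under ammonia may open ring B to the 1,2-dione and reclose with loss of configurational purity, acyl transfer at the hindered ester may be slow, and ammonia may condense with the C3 ketone. The fallback sets out from 11, reverses the order of the deprotections and avoids amine base. The benzoate is cleaved at the silyl ether stage with Me3SnOH (1,2-dichloroethane, 60 °C), giving (2R)-2-hydroxy-2-farnesyl-6-(triisopropylsilyloxy)benzofuran-3(2H)-one F5. The final desilylation (HF·pyridine, pyridine, THF, 0 °C) then takes place in a weakly acidic medium in which the hemiketal alkoxide is not generated, and comes back to the route at 13.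

**Further compounds**

F1 | step 5 | (4E,8E)-2-(benzoyloxy)-2-[2-bromo-5-(triisopropylsilyloxy)phenoxy]-5,9,13-trimethyltetradeca-4,8,12-trienal, racemic | CC(C)=CCC/C(C)=C/CC/C(C)=C/CC(OC(=O)c1ccccc1)(Oc1cc(O[Si](C(C)C)(C(C)C)C(C)C)ccc1Br)C=O
F2 | step 5 | (2R,4E,8E)-2-(benzoyloxy)-2-[2-bromo-5-(triisopropylsilyloxy)phenoxy]-5,9,13-trimethyltetradeca-4,8,12-trienal | CC(C)=CCC/C(C)=C/CC/C(C)=C/C[C@](OC(=O)c1ccccc1)(Oc1cc(O[Si](C(C)C)(C(C)C)C(C)C)ccc1Br)C=O
F3 | step 6 | (2S)-2-(benzoyloxy)-2-[(2E,6E)-3,7,11-trimethyldodeca-2,6,10-trien-1-yl]-3-(triethylsilyloxy)-6-(triisopropylsilyloxy)-2,3-dihydrobenzofuran, mixture of C3 epimers | CC(C)=CCC/C(C)=C/CC/C(C)=C/C[C@@]1(OC(=O)c3ccccc3)Oc2cc(O[Si](C(C)C)(C(C)C)C(C)C)ccc2C1O[Si](CC)(CC)CC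
F4 | step 6 | (2S)-2-(benzoyloxy)-3-hydroxy-2-[(2E,6E)-3,7,11-trimethyldodeca-2,6,10-trien-1-yl]-6-(triisopropylsilyloxy)-2,3-dihydrobenzofuran, mixture of C3 epimers | CC(C)=CCC/C(C)=C/CC/C(C)=C/C[C@@]1(OC(=O)c3ccccc3)Oc2cc(O[Si](C(C)C)(C(C)C)C(C)C)ccc2C1O
F5 | step 8 | (2R)-2-hydroxy-2-[(2E,6E)-3,7,11-trimethyldodeca-2,6,10-trien-1-yl]-6-(triisopropylsilyloxy)benzofuran-3(2H)-one | CC(C)=CCC/C(C)=C/CC/C(C)=C/C[C@@]1(O)Oc2cc(O[Si](C(C)C)(C(C)C)C(C)C)ccc2C1=O
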